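**Plan**

- Retrosynthesis: the quinone is released last from a bis-MOM hydroquinone. Indole B has H at C2 and the fully substituted central ring at C3, so its C2–C3 bond is cut, opening the pyrrole ring to a 2-isocyanophenyl(aryl)methane (isocyanide carbon = C2, CH2 = C3).
- Further cuts: the aryl–CH2 bond (arylzinc + 2-nitrobenzyl bromide), then the indole A C3–core bond (indole + 2,5-dichloro-1,4-benzoquinone), then the pyrrole ring of indole A (Madelung closure of an o-toluidide).
- Forward order: pyrrole ring of indole A (step 2), attachment to the quinone ring (step 3), Cl→OMe exchange, reduction and MOM protection, benzylation, nitro → amine → formamide → isocyanide, pyrrole ring of indole B (step 10), then deprotection and oxidation.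
- Stereochemistry: the target has no stereocentre and no stereogenic double bond, so nothing has to be controlled.

Key step: step 10

Remark: the aryl–quinone axes are taken as freely rotating. The N–H of indole A is carried unprotected and is simply deprotonated first in the strongly basic steps.

**Route**

Step 1
Reactants: 1 2,2-dimethylbut-3-enoic acid; 2 o-toluidine
Product: 4 2,2-dimethyl-N-(2-methylphenyl)but-3-enamide, via acid chloride 3 (not isolated)
Conditions: (COCl)2, DMF (cat.), CH2Cl2, 0 °C → rt; concentrate; then 2, Et3N, CH2Cl2, 0 °C → rt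
Reagents that add atoms: none
Why: Vilsmeier-type activation should turn the acid into its chloride, which acylates the aniline nitrogen (Schotten–Baumann-type amide formation); the quaternary α-carbon rules out ketene formation and alkene migration.

Step 2
Reactants: 4 2,2-dimethyl-N-(2-methylphenyl)but-3-enamide
Product: 5 2-(2-methylbut-3-en-2-yl)-1H-indole (indole A)
Conditions: n-BuLi (3 equiv), THF, −20 °C → rt; H2O
Reagents that add atoms: none
Why: Modified Madelung indole synthesis, in which n-BuLi removes the amide N–H and an ortho-methyl proton, the benzylic anion attacks the amide carbon and loss of LiOH aromatises the ring; the reaction is at its best with acyl groups that have no α-hydrogen, as here.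

Step 3
Reactants: 5 2-(2-methylbut-3-en-2-yl)-1H-indole; 6 2,5-dichloro-1,4-benzoquinone
Product: 8 2,5-dichloro-3-[2-(2-methylbut-3-en-2-yl)-1H-indol-3-yl]-1,4-benzoquinone, via dichloro hydroquinone 7 (not isolated)
Conditions: AcOH, rt → 40 °C, argon; then DDQ, THF, rt
Reagents that add atoms: none
Why: Acid-promoted conjugate addition (Friedel–Crafts-type Michael reaction) of indole C3 to one of the two equivalent unsubstituted quinone carbons should give the aryl hydroquinone, which DDQ dehydrogenates to the quinone; acetic acid is mild enough for the tert-allyl group, and the mono-adduct is less electrophilic than the starting quinone.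

Step 4
Reactants: 8 2,5-dichloro-3-[2-(2-methylbut-3-en-2-yl)-1H-indol-3-yl]-1,4-benzoquinone
Product: 9 2,5-dimethoxy-3-[2-(2-methylbut-3-en-2-yl)-1H-indol-3-yl]-1,4-benzoquinone
Conditions: NaOMe (3 equiv), MeOH/THF, 0 °C → rt; aq. NH4Cl
Reagents that add atoms: sodium methoxide, [Na+].[O-]C
Why: Nucleophilic vinylic substitution by addition–elimination, since each chlorine sits on the β-carbon of a vinylogous acid chloride and is displaced by methoxide, in analogy to the hydrolysis of such chloro(indolyl)quinones at C–Cl by hydroxide in methanol.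

Step 5
Reactants: 9 2,5-dimethoxy-3-[2-(2-methylbut-3-en-2-yl)-1H-indol-3-yl]-1,4-benzoquinone
Product: 11 3-[3,6-dimethoxy-2,5-bis(methoxymethoxy)phenyl]-2-(2-methylbut-3-en-2-yl)-1H-indole, via dimethoxy hydroquinone 10 (not isolated)
Conditions: Na2S2O4, THF/H2O, rt; extraction under argon; then MOMCl, iPr2NEt, Bu4NI (cat.), CH2Cl2, 0 °C → reflux
Reagents that add atoms: chloromethyl methyl ether, COCCl
Why: Dithionite reduces the quinone to the hydroquinone, and Williamson-type O-alkylation with MOMCl under a tertiary amine base should cap both phenols while the non-ionised indole N–H stays free.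

Step 6
Reactants: 11 3-[3,6-dimethoxy-2,5-bis(methoxymethoxy)phenyl]-2-(2-methylbut-3-en-2-yl)-1H-indole; 12 2-nitrobenzyl bromide
Product: 15 3-[3,6-dimethoxy-2,5-bis(methoxymethoxy)-4-(2-nitrobenzyl)phenyl]-2-(2-methylbut-3-en-2-yl)-1H-indole, via N,C-dilithio species 13 (not isolated), via N,C-bis(chlorozinc) species 14 (not isolated)
Conditions: n-BuLi (2.3 equiv), TMEDA, THF, −78 → 0 °C; ZnCl2 (2.5 equiv), 0 °C → rt; then 12, Pd(PPh3)4 (5 mol %), rt → 45 °C; aq. NH4Cl
Reagents that add atoms: none
Why: After N-deprotonation, directed ortho-metalation should occur at the only free position of the central ring, flanked by OMOM and OMe, and transmetalation to zinc sets up a Negishi cross-coupling in which zerovalent palladium inserts into the benzylic C–Br bond; the organozinc tolerates the nitro group and the hindered N-zinc indolide is too weak a nucleophile to compete.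

Step 7
Reactants: 15 3-[3,6-dimethoxy-2,5-bis(methoxymethoxy)-4-(2-nitrobenzyl)phenyl]-2-(2-methylbut-3-en-2-yl)-1H-indole
Product: 16 2-({2,5-dimethoxy-3,6-bis(methoxymethoxy)-4-[2-(2-methylbut-3-en-2-yl)-1H-indol-3-yl]phenyl}methyl)aniline
Conditions: Fe powder, NH4Cl, EtOH/H2O, 75 °C
Reagents that add atoms: none
Why: Béchamp-type reduction with iron under near-neutral conditions should convert the nitro group into the aniline without touching the terminal alkene, the MOM acetals or the indole.

Step 8
Reactants: 16 2-({2,5-dimethoxy-3,6-bis(methoxymethoxy)-4-[2-(2-methylbut-3-en-2-yl)-1H-indol-3-yl]phenyl}methyl)aniline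
Product: 17 N-[2-({2,5-dimethoxy-3,6-bis(methoxymethoxy)-4-[2-(2-methylbut-3-en-2-yl)-1H-indol-3-yl]phenyl}methyl)phenyl]formamide
Conditions: N-formylsaccharin, THF, rt; aq. NaHCO3
Reagents that add atoms: N-formylsaccharin, O=CN1C(=O)c2ccccc2S1(=O)=O
Why: N-Formylation by acyl transfer from an activated formamide to the aniline nitrogen, which is far more nucleophilic than the indole N–H.

Step 9
Reactants: 17 N-[2-({2,5-dimethoxy-3,6-bis(methoxymethoxy)-4-[2-(2-methylbut-3-en-2-yl)-1H-indol-3-yl]phenyl}methyl)phenyl]formamide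
Product: 18 3-[4-(2-isocyanobenzyl)-3,6-dimethoxy-2,5-bis(methoxymethoxy)phenyl]-2-(2-methylbut-3-en-2-yl)-1H-indole
Conditions: POCl3, Et3N (excess), CH2Cl2, −20 → 0 °C; aq. Na2CO3
Reagents that add atoms: none
Why: Ugi-type dehydration of an N-aryl formamide, in which O-phosphorylation and elimination by Et3N give the isocyanide while the excess amine keeps the medium basic for the MOM acetals.

Step 10
Reactants: 18 3-[4-(2-isocyanobenzyl)-3,6-dimethoxy-2,5-bis(methoxymethoxy)phenyl]-2-(2-methylbut-3-en-2-yl)-1H-indole
Product: 19 3-[4-(1H-indol-3-yl)-3,6-dimethoxy-2,5-bis(methoxymethoxy)phenyl]-2-(2-methylbut-3-en-2-yl)-1H-indole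
Conditions: LiN(iPr)2 (3.5 equiv), diglyme/THF, −78 °C → rt; aq. NH4Cl
Reagents that add atoms: none
Why: Once the indole A N–H has taken up one equivalent of base, LiN(iPr)2 should remove a proton from the doubly benzylic CH2; the carbanion adds to the divalent isocyanide carbon, and the resulting 3H-indol-2-yl anion isomerises by proton transfer to the N-lithioindole, which aqueous NH4Cl protonates. The closest known reaction is the Saegusa–Ito indole synthesis, the base-induced cyclisation of ortho-alkylphenyl isocyanides to 3-substituted indoles. The pyrrole ring of indole B closes in a 5-endo-dig mode, the isocyanide carbon becoming C2 and the former CH2 becoming C3. No stereocentre is created. The step needs deprotonation at the CH2 to outrun addition of the amide to the isocyanide and any ring or acetal metalation; the acidifying ortho-isocyanophenyl group, the second aryl ring, the absence of a free position on the central ring and the bulk of the base should secure this. The crowded indole B–core bond is already in place as a flexible aryl–CH2 bond before the ring forms.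

Step 11
Reactants: 19 3-[4-(1H-indol-3-yl)-3,6-dimethoxy-2,5-bis(methoxymethoxy)phenyl]-2-(2-methylbut-3-en-2-yl)-1H-indole
Product: 21 2,5-dimethoxy-3-(1H-indol-3-yl)-6-[2-(2-methylbut-3-en-2-yl)-1H-indol-3-yl]-1,4-benzoquinone (CNP0103667.0), via free hydroquinone 20 (not isolated)
Conditions: HCl (3 M aq.), MeOH/THF, rt → 40 °C, argon; then Ag2O, CH2Cl2, rt
Reagents that add atoms: none
Why: Acid-catalysed acetal methanolysis should remove both MOM groups, methanol trapping the methoxymethyl cation as dimethoxymethane, and Ag2O then dehydrogenates the electron-rich hydroquinone to the 1,4-benzoquinone; the aryl methyl ethers are inert to dilute acid at the hydroquinone stage.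

**Compound list**

1 | 2,2-dimethylbut-3-enoic acid | C=CC(C)(C)C(=O)O | starting material
2 | o-toluidine (2-methylaniline) | Cc1ccccc1N | starting material
3 | 2,2-dimethylbut-3-enoyl chloride | C=CC(C)(C)C(Cl)=O | intermediate
4 | 2,2-dimethyl-N-(2-methylphenyl)but-3-enamide | C=CC(C)(C)C(=O)Nc1ccccc1C | intermediate
5 | 2-(2-methylbut-3-en-2-yl)-1H-indole | C=CC(C)(C)c1cc2ccccc2[nH]1 | intermediate
6 | 2,5-dichloro-1,4-benzoquinone | O=C1C=C(Cl)C(=O)C=C1Cl | starting material
7 | 2,5-dichloro-3-[2-(2-methylbut-3-en-2-yl)-1H-indol-3-yl]benzene-1,4-diol | Oc1cc(Cl)c(O)c(-c2c(C(C)(C)C=C)[nH]c3ccccc23)c1Cl | intermediate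
8 | 2,5-dichloro-3-[2-(2-methylbut-3-en-2-yl)-1H-indol-3-yl]-1,4-benzoquinone | O=C1C=C(Cl)C(=O)C(c2c(C(C)(C)C=C)[nH]c3ccccc23)=C1Cl | intermediate
9 | 2,5-dimethoxy-3-[2-(2-methylbut-3-en-2-yl)-1H-indol-3-yl]-1,4-benzoquinone | O=C1C=C(OC)C(=O)C(c2c(C(C)(C)C=C)[nH]c3ccccc23)=C1OC | intermediate
10 | 2,5-dimethoxy-3-[2-(2-methylbut-3-en-2-yl)-1H-indol-3-yl]benzene-1,4-diol | COc1cc(O)c(OC)c(-c2c(C(C)(C)C=C)[nH]c3ccccc23)c1O | intermediate
11 | 3-[3,6-dimethoxy-2,5-bis(methoxymethoxy)phenyl]-2-(2-methylbut-3-en-2-yl)-1H-indole | COCOc1cc(OC)c(OCOC)c(-c2c(C(C)(C)C=C)[nH]c3ccccc23)c1OC | intermediate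
12 | 2-nitrobenzyl bromide | O=[N+]([O-])c1ccccc1CBr | starting material
13 | 1-lithio-3-[4-lithio-3,6-dimethoxy-2,5-bis(methoxymethoxy)phenyl]-2-(2-methylbut-3-en-2-yl)indole | [Li]c1c(OCOC)c(OC)c(-c2c(C(C)(C)C=C)n([Li])c3ccccc23)c(OCOC)c1OC | intermediate
14 | 1-(chlorozincio)-3-[4-(chlorozincio)-3,6-dimethoxy-2,5-bis(methoxymethoxy)phenyl]-2-(2-methylbut-3-en-2-yl)indole | Cl[Zn]c1c(OCOC)c(OC)c(-c2c(C(C)(C)C=C)n([Zn]Cl)c3ccccc23)c(OCOC)c1OC | intermediate
15 | 3-[3,6-dimethoxy-2,5-bis(methoxymethoxy)-4-(2-nitrobenzyl)phenyl]-2-(2-methylbut-3-en-2-yl)-1H-indole | O=[N+]([O-])c1ccccc1Cc1c(OCOC)c(OC)c(-c2c(C(C)(C)C=C)[nH]c3ccccc23)c(OCOC)c1OC | intermediate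
16 | 2-({2,5-dimethoxy-3,6-bis(methoxymethoxy)-4-[2-(2-methylbut-3-en-2-yl)-1H-indol-3-yl]phenyl}methyl)aniline | Nc1ccccc1Cc1c(OCOC)c(OC)c(-c2c(C(C)(C)C=C)[nH]c3ccccc23)c(OCOC)c1OC | intermediate
17 | N-[2-({2,5-dimethoxy-3,6-bis(methoxymethoxy)-4-[2-(2-methylbut-3-en-2-yl)-1H-indol-3-yl]phenyl}methyl)phenyl]formamide | O=CNc1ccccc1Cc1c(OCOC)c(OC)c(-c2c(C(C)(C)C=C)[nH]c3ccccc23)c(OCOC)c1OC | intermediate
18 | 3-[4-(2-isocyanobenzyl)-3,6-dimethoxy-2,5-bis(methoxymethoxy)phenyl]-2-(2-methylbut-3-en-2-yl)-1H-indole | [C-]#[N+]c1ccccc1Cc1c(OCOC)c(OC)c(-c2c(C(C)(C)C=C)[nH]c3ccccc23)c(OCOC)c1OC | intermediate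
19 | 3-[4-(1H-indol-3-yl)-3,6-dimethoxy-2,5-bis(methoxymethoxy)phenyl]-2-(2-methylbut-3-en-2-yl)-1H-indole | C=CC(C)(C)c1[nH]c2ccccc2c1-c1c(OC)c(OCOC)c(-c2c[nH]c3ccccc23)c(OC)c1OCOC | intermediate
20 | 2-(1H-indol-3-yl)-3,6-dimethoxy-5-[2-(2-methylbut-3-en-2-yl)-1H-indol-3-yl]benzene-1,4-diol | C=CC(C)(C)c1[nH]c2ccccc2c1-c1c(OC)c(O)c(-c2c[nH]c3ccccc23)c(OC)c1O | intermediate
21 | 2,5-dimethoxy-3-(1H-indol-3-yl)-6-[2-(2-methylbut-3-en-2-yl)-1H-indol-3-yl]-1,4-benzoquinone (CNP0103667.0) | C=CC(C)(C)c1[nH]c2ccccc2c1C1=C(OC)C(=O)C(c2c[nH]c3ccccc23)=C(OC)C1=O | target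

**Step count**

Total: 11 steps. Longest linear sequence: 11 steps (1 → 21); 2, 6 and 12 enter as purchased materials.

**Steps most likely to fail**

Step 10. The amide base may add to the isocyanide carbon (a formamidine would result on work-up), or deprotonation of the crowded CH2 between two ortho-alkoxy groups may be too slow, so that the isocyanide is consumed by other paths. The fallback sets out from formamide 17 and leaves out the isocyanide. A Madelung-type closure in its alkyllithium variant (s-BuLi, 4 equiv, THF, −40 °C → rt) lithiates both N–H groups and then the doubly benzylic carbon; the carbanion attacks the N-lithio formamide carbon and loss of LiOH gives 19 directly, where the route is rejoined. An alkyllithium stronger and smaller than the amide base can be used here because no isocyanide is present to be attacked. No new compound is formed on this path (F0).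

Step 6. Electron transfer from the organometallic to the nitroarene, homocoupling of the benzylic bromide, or N-benzylation of the metalated indole nitrogen may erode the cross-coupling. The fallback sets out from 11. The same dilithiation is followed by trapping with 2-isopropoxy-4,4,5,5-tetramethyl-1,3,2-dioxaborolane, and aqueous work-up should give the isolable pinacol boronate 3-[3,6-dimethoxy-2,5-bis(methoxymethoxy)-4-(4,4,5,5-tetramethyl-1,3,2-dioxaborolan-2-yl)phenyl]-2-(2-methylbut-3-en-2-yl)-1H-indole F1. Suzuki–Miyaura coupling of this boronate with 12 (PdCl2(dppf), K3PO4, THF/H2O, 60 °C) rejoins the route at 15. No reducing organometallic meets the nitro group, and the indole nitrogen is neutral during the coupling.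

Step 4. Methoxide may add at the unsubstituted quinone carbon instead of displacing chloride, or the exchange may stop halfway or be blurred by partial hydrolysis. The fallback sets out from 8. Exhaustive hydrolysis (NaOH, MeOH/H2O, reflux; acidic work-up) drives everything to the doubly ionised, further-attack-resistant 2,5-dihydroxy-3-[2-(2-methylbut-3-en-2-yl)-1H-indol-3-yl]-1,4-benzoquinone F2. O-Methylation of its two acidic vinylogous-acid hydroxyls with Me3SiCHN2 (MeOH/toluene, 0 °C), which leaves the indole N–H alone, rejoins the route at 9.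

**Further compounds**

F0 | step 10 | none | none
F1 | step 6 | 3-[3,6-dimethoxy-2,5-bis(methoxymethoxy)-4-(4,4,5,5-tetramethyl-1,3,2-dioxaborolan-2-yl)phenyl]-2-(2-methylbut-3-en-2-yl)-1H-indole | CC1(C)OB(OC1(C)C)c1c(OCOC)c(OC)c(-c2c(C(C)(C)C=C)[nH]c3ccccc23)c(OCOC)c1OC
F2 | step 4 | 2,5-dihydroxy-3-[2-(2-methylbut-3-en-2-yl)-1H-indol-3-yl]-1,4-benzoquinone | O=C1C=C(O)C(=O)C(c2c(C(C)(C)C=C)[nH]c3ccccc23)=C1O
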